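**Retrosynthetic overview**
- The target has benzene ring A (C4a–C8a), 2H-pyran ring B (O1–C4) and 4-hydroxy-2-pyrone ring C, joined through C6–CH2. The bridge is cut first, giving chromene, pyrone and one CH2 unit (Mannich/Michael union). The C3=C4 alkene is traced back to the chroman by dehydrogenation.
- Key disconnection: O1–C8a (ring B) and C7–C8 (ring A) of the chroman are cut in one operation. Both rings unfold to an open chain holding a silyl-masked tertiary carbinol, a 1,3-diketone (C8a, C9) and a dioxinone that stores C5–C6–C7 as a latent acylketene.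
- Enabling feature: O1–C8a=C8–C9(=O) across rings A and B is a vinylogous ester. C8a is therefore a masked 1,3-diketone carbonyl that forms a six-membered ring with the carbinol oxygen. The 1,3,5-oxygen pattern C5/C7/C8a of ring A is a masked triketone.
- Ring order: ring B (O1–C8a), then ring A (C7–C8) in the same flask. Ring C is made separately from 3-pentanone and malonyl dichloride.
- The chain is assembled on 2,2,6-trimethyl-1,3-dioxin-4-one by acetylation, alkylation and acylation. The only stereocentre is bought with (S)-2-methylbutanoic acid.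

Key step: step 7

Remark on the chemistry: chromene numbers of the target (O1, C2–C4, C4a, C5–C8, C8a) are used for the same atoms in all precursors, and C9 is the ketone carbon on C8. The methine that becomes C4a is doubly activated and configurationally labile in every open-chain precursor. It is drawn without configuration because it ends as sp2.

**Step 1**
Reactants: 1 2,2,6-trimethyl-4H-1,3-dioxin-4-one
Product: 2 2,2-dimethyl-6-(2-oxopropyl)-4H-1,3-dioxin-4-one
Conditions: LiN(iPr)2 (2 equiv), 1 (2 equiv), THF, −78 °C; AcCl (1 equiv), −78 to −30 °C; aq NH4Cl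
Reagents that add atoms: acetyl chloride, CC(=O)Cl
Why: γ-C-acylation of the lithium dienolate of 1 (vinylogous Claisen condensation), in which the second equivalent of dienolate deprotonates the more acidic product and so stops double acylation.

**Step 2**
Reactants: 3 3-methylbutane-1,3-diol
Product: 4 4-iodo-2-methylbutan-2-ol
Conditions: PPh3, I2, imidazole, CH2Cl2, 0 to 23 °C
Reagents that add atoms: iodine, [I][I]
Why: Appel-type iodination is an SN2 process and should touch only the primary hydroxyl, the tertiary one being too hindered for displacement.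

**Step 3**
Reactants: 4 4-iodo-2-methylbutan-2-ol
Product: 5 triethyl[(4-iodo-2-methylbutan-2-yl)oxy]silane
Conditions: Et3SiOTf, 2,6-lutidine, CH2Cl2, −78 to 0 °C
Reagents that add atoms: triethylsilyl triflate, CC[Si](CC)(CC)OS(=O)(=O)C(F)(F)F
Why: Silylation of a hindered tertiary alcohol with a silyl triflate and a non-nucleophilic base gives an ether that survives carbonate and amide bases yet falls to catalytic acid in step 7.

**Step 4**
Reactants: 2 2,2-dimethyl-6-(2-oxopropyl)-4H-1,3-dioxin-4-one; 5 triethyl[(4-iodo-2-methylbutan-2-yl)oxy]silane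
Product: 6 2,2-dimethyl-6-[6-methyl-2-oxo-6-(triethylsilyloxy)heptan-3-yl]-4H-1,3-dioxin-4-one
Conditions: K2CO3, DMF, 45 °C
Reagents that add atoms: none
Why: Classical C-alkylation of a β-dicarbonyl-type carbanion (the CH2 between ketone and dioxinone is the most acidic site) by SN2 at an unhindered primary iodide, and the new methine is labile and needs no control.

**Step 5**
Reactants: 7 (S)-2-methylbutanoic acid
Product: 9 (S)-N-methoxy-N,2-dimethylbutanamide, via acyl imidazolide 8 (not isolated)
Conditions: 1,1'-carbonyldiimidazole, CH2Cl2, 23 °C; then MeNH(OMe)·HCl, 23 °C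
Reagents that add atoms: N,O-dimethylhydroxylamine hydrochloride, CNOC.Cl; 1,1'-carbonyldiimidazole, O=C(n1ccnc1)n1ccnc1 (its imidazolyl group stands only in 8)
Why: Acyl imidazolide activation and aminolysis (Weinreb amide synthesis) uses no base strong enough to enolise the α-branched acyl group, so the (S)-centre of the chiral pool acid should be kept.

**Step 6**
Reactants: 6 2,2-dimethyl-6-[6-methyl-2-oxo-6-(triethylsilyloxy)heptan-3-yl]-4H-1,3-dioxin-4-one; 9 (S)-N-methoxy-N,2-dimethylbutanamide
Product: 10 6-[(9S)-2,9-dimethyl-6,8-dioxo-2-(triethylsilyloxy)undecan-5-yl]-2,2-dimethyl-4H-1,3-dioxin-4-one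
Conditions: LiN(iPr)2 (2.1 equiv), THF, −78 to −40 °C; 9, −78 to −20 °C; aq NH4Cl, rapid chromatography
Reagents that add atoms: none
Why: Dianion Claisen-type acylation, in which the second deprotonation occurs at the terminal CH3 (C8), this most reactive carbanion adds to the Weinreb amide, and the chelated tetrahedral adduct persists until the quench and so shields the (S)-centre from base.

**Step 7**
Reactants: 10 6-[(9S)-2,9-dimethyl-6,8-dioxo-2-(triethylsilyloxy)undecan-5-yl]-2,2-dimethyl-4H-1,3-dioxin-4-one
Product: 14 (2S)-1-(5,7-dihydroxy-2,2-dimethyl-3,4-dihydro-2H-chromen-8-yl)-2-methylbutan-1-one, via hydroxy diketo-dioxinone 11 (not isolated), via pyranylidene ketone 12 (not isolated), via acylketene 13 (not isolated)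
Conditions: TsOH·H2O (0.1 equiv), wet toluene (0.01 M), 40 °C; then 4 Å molecular sieves, 110 °C, N2 sweep
Reagents that add atoms: none
Why: Proposed new method: catalytic acid and the water of TsOH·H2O free the tertiary carbinol (11) under conditions too gentle to ionise a saturated tertiary alcohol, its oxygen adds 6-exo-trig to the C8a carbonyl of the protonated 1,3-diketone and the former carbonyl oxygen leaves as water (recycled for the next desilylation) to give vinylogous ester 12 (O1–C8a, ring B); at 110 °C the dioxinone of 12 loses acetone by retro-[4+2] to acylketene 13, whose C5 enol is a dienylketene (C7=C6, C5=C4a, C8a=C8) that closes C7–C8 by disrotatory 6π electrocyclisation and tautomerises to the phenol (ring A). The closest known reaction types are the thermolysis of diketo-dioxinones to acylketenes with late aromatisation to resorcylates, the cyclodehydration of δ-hydroxy-1,3-diketones, and the dienylketene closure that ends a Danheiser benzannulation; new is their merger into a Claisen-type (C8 onto C7) closure that delivers an acylphloroglucinol ether. No stereocentre is created: the labile C4a methine becomes sp2, and the (S)-centre is a spectator next to a vinylogous-ester carbonyl that is conjugated away from it. Site selectivity for O1: attack at C8a gives a six-membered ring whereas C9 would need an eight-membered one, and addition to the dioxinone carbon C5 is reversible and unproductive below the cycloreversion temperature. Mode selectivity for ring A: etherification of the C8a oxygen removes the only oxygen nucleophile that could reach C7 through a six-membered ring (the usual 2-pyrone pathway), and conjugation with O1 deactivates the C9 carbonyl toward the competing aldol closure (C6 onto C9) that leads to resorcylates. The acyl group next to O1 and the single free position at C6 are thus fixed by the order of the chain and not by aromatic substitution.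

**Step 8**
Reactants: 14 (2S)-1-(5,7-dihydroxy-2,2-dimethyl-3,4-dihydro-2H-chromen-8-yl)-2-methylbutan-1-one
Product: 15 (2S)-1-(5,7-dihydroxy-2,2-dimethyl-2H-chromen-8-yl)-2-methylbutan-1-one
Conditions: DDQ (1.1 equiv), 1,4-dioxane, 90 °C
Reagents that add atoms: none
Why: DDQ dehydrogenation of a 2,2-dimethylchroman, in which hydride abstraction from benzylic C4 (stabilised by O1, 5-OH and 7-OH) and loss of a C3 proton give the conjugated chromene without involving the remote (S)-centre.

**Step 9**
Reactants: 16 3-pentanone
Product: 17 trimethyl(pent-2-en-3-yloxy)silane (E/Z mixture)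
Conditions: Me3SiOTf, Et3N, Et2O, 0 °C
Reagents that add atoms: trimethylsilyl triflate, C[Si](C)(C)OS(=O)(=O)C(F)(F)F
Why: Soft enolisation and O-silylation of a symmetrical ketone raises no regiochemical question, and the alkene geometry is irrelevant because it is lost in ring C.

**Step 10**
Reactants: 17 trimethyl(pent-2-en-3-yloxy)silane
Product: 18 6-ethyl-4-hydroxy-5-methyl-2H-pyran-2-one
Conditions: malonyl dichloride, Et2O, −78 to 23 °C
Reagents that add atoms: malonyl dichloride, O=C(Cl)CC(=O)Cl
Why: One acid chloride C-acylates the silyl enol ether and the second O-acylates the enol oxygen with loss of Me3SiCl, the established [3+3] route from silyl enol ethers to 4-hydroxy-2-pyrones, which places methyl at C5 and ethyl at C6 of ring C.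

**Step 11**
Reactants: 15 (2S)-1-(5,7-dihydroxy-2,2-dimethyl-2H-chromen-8-yl)-2-methylbutan-1-one; 18 6-ethyl-4-hydroxy-5-methyl-2H-pyran-2-one
Product: 21 3-({5,7-dihydroxy-2,2-dimethyl-8-[(2S)-2-methylbutanoyl]-2H-chromen-6-yl}methyl)-6-ethyl-4-hydroxy-5-methyl-2H-pyran-2-one (target), via Mannich base 19 (not isolated), via pyrone methide 20 (not isolated)
Conditions: 18, Me2N=CH2+ I− (1.0 equiv), CHCl3, 23 °C; then 15, 45 °C
Reagents that add atoms: Eschenmoser's salt (N,N-dimethylmethyleneiminium iodide), C=[N+](C)C.[I-]
Why: Mannich reaction at C3 of the acidic pyrone, retro-Michael loss of dimethylamine to methide 20 and Friedel–Crafts-type Michael addition of C6 of 15, the only free carbon of ring A (three-component Mannich/Michael union of the carba-Betti type), with full conversion of 18 into 19 before 15 is added so that symmetrical bis-pyrone formation is suppressed.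

**Compound list**
1 | 2,2,6-trimethyl-4H-1,3-dioxin-4-one | CC1=CC(=O)OC(C)(C)O1 | starting material
2 | 2,2-dimethyl-6-(2-oxopropyl)-4H-1,3-dioxin-4-one | CC(=O)CC1=CC(=O)OC(C)(C)O1 | intermediate
3 | 3-methylbutane-1,3-diol | CC(C)(O)CCO | starting material
4 | 4-iodo-2-methylbutan-2-ol | CC(C)(O)CCI | intermediate
5 | triethyl[(4-iodo-2-methylbutan-2-yl)oxy]silane | CC[Si](CC)(CC)OC(C)(C)CCI | intermediate
6 | 2,2-dimethyl-6-[6-methyl-2-oxo-6-(triethylsilyloxy)heptan-3-yl]-4H-1,3-dioxin-4-one (labile methine, both configurations) | CC(=O)C(CCC(C)(C)O[Si](CC)(CC)CC)C1=CC(=O)OC(C)(C)O1 | intermediate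
7 | (S)-2-methylbutanoic acid | CC[C@H](C)C(=O)O | starting material
8 | (2S)-1-(1H-imidazol-1-yl)-2-methylbutan-1-one | CC[C@H](C)C(=O)n1ccnc1 | intermediate
9 | (S)-N-methoxy-N,2-dimethylbutanamide | CC[C@H](C)C(=O)N(C)OC | intermediate
10 | 6-[(9S)-2,9-dimethyl-6,8-dioxo-2-(triethylsilyloxy)undecan-5-yl]-2,2-dimethyl-4H-1,3-dioxin-4-one (labile C5' methine) | CC[C@H](C)C(=O)CC(=O)C(CCC(C)(C)O[Si](CC)(CC)CC)C1=CC(=O)OC(C)(C)O1 | intermediate
11 | 6-[(9S)-2-hydroxy-2,9-dimethyl-6,8-dioxoundecan-5-yl]-2,2-dimethyl-4H-1,3-dioxin-4-one | CC[C@H](C)C(=O)CC(=O)C(CCC(C)(C)O)C1=CC(=O)OC(C)(C)O1 | intermediate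
12 | 6-{6,6-dimethyl-2-[(3S)-3-methyl-2-oxopentylidene]oxan-3-yl}-2,2-dimethyl-4H-1,3-dioxin-4-one (alkene geometry not fixed) | CC[C@H](C)C(=O)C=C1OC(C)(C)CCC1C2=CC(=O)OC(C)(C)O2 | intermediate
13 | 3-{6,6-dimethyl-2-[(3S)-3-methyl-2-oxopentylidene]oxan-3-yl}-3-oxoprop-1-en-1-one (acylketene) | CC[C@H](C)C(=O)C=C1OC(C)(C)CCC1C(=O)C=C=O | intermediate
14 | (2S)-1-(5,7-dihydroxy-2,2-dimethyl-3,4-dihydro-2H-chromen-8-yl)-2-methylbutan-1-one | CC[C@H](C)C(=O)c1c(O)cc(O)c2c1OC(C)(C)CC2 | intermediate
15 | (2S)-1-(5,7-dihydroxy-2,2-dimethyl-2H-chromen-8-yl)-2-methylbutan-1-one | CC[C@H](C)C(=O)c1c(O)cc(O)c2c1OC(C)(C)C=C2 | intermediate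
16 | 3-pentanone | CCC(=O)CC | starting material
17 | trimethyl(pent-2-en-3-yloxy)silane (E/Z mixture) | CC=C(CC)O[Si](C)(C)C | intermediate
18 | 6-ethyl-4-hydroxy-5-methyl-2H-pyran-2-one | CCc1oc(=O)cc(O)c1C | intermediate
19 | 3-[(dimethylamino)methyl]-6-ethyl-4-hydroxy-5-methyl-2H-pyran-2-one | CCc1oc(=O)c(CN(C)C)c(O)c1C | intermediate
20 | 6-ethyl-5-methyl-3-methylidene-2H-pyran-2,4(3H)-dione | CCC1=C(C)C(=O)C(=C)C(=O)O1 | intermediate
21 | 3-({5,7-dihydroxy-2,2-dimethyl-8-[(2S)-2-methylbutanoyl]-2H-chromen-6-yl}methyl)-6-ethyl-4-hydroxy-5-methyl-2H-pyran-2-one | CCc1oc(=O)c(Cc2c(O)c3c(c(C(=O)[C@@H](C)CC)c2O)OC(C)(C)C=C3)c(O)c1C | target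

Total step count: 11
Longest linear sequence: 7 steps (2, 3, 4, 6, 7, 8, 11)

**Steps most likely to fail**

**1. Step 7 (bears the label).**
- What may go wrong: the acylketene may be intercepted by the silanol or by traces of water, followed by decarboxylation. The aldol mode of closure (C6 onto C9) may compete once acid and heat are combined. Long acid exposure may erode the (S)-centre by enolisation.
- Fallback, from 10 back to 14, splits the cascade into three known operations and replaces the pericyclic closure by an anionic one. HF·pyridine in MeCN at 0 °C, then PPTS with 4 Å sieves in CH2Cl2 at 23 °C, should remove the silyl group and complete the cyclodehydration, so that vinylogous ester 12 is isolated with the O1–C8a bond in place. Brief heating of 12 in toluene with methanol (5 equiv) traps the acylketene as the methyl β-keto ester F1. Mg(OMe)2 in MeOH then effects the chelation-controlled Claisen (Dieckmann-type) cyclisation of C8 onto the ester carbon C7, and acid work-up should give 14.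

**2. Step 6.**
- What may go wrong: incomplete second deprotonation of the α-branched keto-dioxinone, or proton transfer from the amide to the dianion, would stall the acylation. The product may also aromatise by aldol closure during work-up or on silica.
- Fallback, from 6 and 9 back to 10, is addition to an aldehyde followed by oxidation instead of acyl substitution. iBu2AlH in CH2Cl2 at −78 °C reduces 9 to (S)-2-methylbutanal F2, which is used at once. The dianion of 6 adds to this far more electrophilic partner at −78 °C to give the β-hydroxy ketone F3 as a diastereomer mixture. Dess–Martin periodinane buffered with NaHCO3 in CH2Cl2 oxidises F3 to 10.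

**3. Step 8.**
- What may go wrong: over-oxidation of the free phloroglucinol ring, or addition of the reduced quinone to the intermediate quinone methide, may consume material.
- Fallback, from 14 back to 15, is radical halogenation and elimination on a protected ring instead of hydride abstraction. Ac2O and pyridine give the chroman diacetate F4. NBS with AIBN in PhCF3 at 80 °C brominates benzylic C4 to the 4-bromochroman F5. DBU in toluene eliminates to the chromene diacetate F6. K2CO3 in MeOH at 0 °C removes both acetates to return 15.

**Further compounds**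
F1 | step 7 | methyl 3-{6,6-dimethyl-2-[(3S)-3-methyl-2-oxopentylidene]oxan-3-yl}-3-oxopropanoate | CC[C@H](C)C(=O)C=C1OC(C)(C)CCC1C(=O)CC(=O)OC
F2 | step 6 | (S)-2-methylbutanal | CC[C@H](C)C=O
F3 | step 6 | 6-[(9S)-8-hydroxy-2,9-dimethyl-6-oxo-2-(triethylsilyloxy)undecan-5-yl]-2,2-dimethyl-4H-1,3-dioxin-4-one | CC[C@H](C)C(O)CC(=O)C(CCC(C)(C)O[Si](CC)(CC)CC)C1=CC(=O)OC(C)(C)O1
F4 | step 8 | 2,2-dimethyl-8-[(2S)-2-methylbutanoyl]-3,4-dihydro-2H-chromene-5,7-diyl diacetate | CC[C@H](C)C(=O)c1c(OC(C)=O)cc(OC(C)=O)c2c1OC(C)(C)CC2
F5 | step 8 | 4-bromo-2,2-dimethyl-8-[(2S)-2-methylbutanoyl]-3,4-dihydro-2H-chromene-5,7-diyl diacetate | CC[C@H](C)C(=O)c1c(OC(C)=O)cc(OC(C)=O)c2c1OC(C)(C)CC2Br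
F6 | step 8 | 2,2-dimethyl-8-[(2S)-2-methylbutanoyl]-2H-chromene-5,7-diyl diacetate | CC[C@H](C)C(=O)c1c(OC(C)=O)cc(OC(C)=O)c2c1OC(C)(C)C=C2
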